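**Retrosynthetic overview**

1. Sigmoidin D ⇒ (global desilylation) the persilylated (2S)-flavanone ⇒ cut C2–C3 of pyranone ring C: an aryl benzyl ether in which C3 is the diazo carbon of a diazoacetyl group and C2 is still the O1–CH2–Ar methylene. Ring C is the last ring formed, by a diastereoselective Rh(II)-carbenoid 1,6-C–H insertion.
2. Enabling feature: C2 is flanked by ring oxygen O1 and the para-oxygenated B ring and lies 1,6 to C3 (C3–C4–C4a–C8a–O1–C2). In the open form its C–H bonds are therefore the only ones within reach of an acyl carbene at C3 and the most hydridic in the molecule. The O5 substituent ortho to C4 twists the acyl group out of the A-ring plane, away from the planar oxonium-ylide pathway.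
3. Diazoketone ⇒ (detrifluoroacetylative diazo transfer) methyl ketone ⇒ (Mitsunobu C–O bond) 2-hydroxy-4,6-bis(silyloxy)acetophenone + (3S)-chromanol benzylic alcohol.
4. Chromanol fragment ⇒ (LiAlH4: benzylic epoxide opening plus ester reduction) (3S,4S)-epoxide ⇒ (Jacobsen–Katsuki epoxidation, sets the chroman C3) 2,2-dimethylchromene ester ⇒ (aryl propargyl ether Claisen/oxa-6π) methyl 3,4-dihydroxybenzoate + 3-chloro-3-methylbut-1-yne.
5. Ring order: dihydropyran ring of the chroman first (step 2), pyranone ring C last (step 10); aromatic rings A and B are bought.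

Key step: step 10

Assumption: the (S,S)-Mn(salen) catalyst is taken to give the (3S,4S)-epoxide in step 4 (by analogy with other 2,2-dimethylchromenes); if a model run shows the opposite sense, the enantiomeric catalyst is used with no other change. Step 10 uses whichever enantiomer of Rh2(PTTL)4 delivers the (2S) sense of induction in a model run.

**Route**

Step 1
Reactants: 1 methyl 3,4-dihydroxybenzoate; 2 3-chloro-3-methylbut-1-yne
Product: 3 methyl 3-hydroxy-4-[(2-methylbut-3-yn-2-yl)oxy]benzoate
Conditions: K2CO3 (1.05 equiv), KI (cat.), CuI (cat.), acetone, 55 °C, N2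
Reagents that add atoms: none
Why: One equivalent of base ionizes the more acidic 4-OH (para to the ester) selectively, and the copper-assisted propargylic substitution (Williamson-type etherification) should place the tertiary propargyl group on O4.

Step 2
Reactants: 3 propargyl ether
Product: 4 methyl 8-hydroxy-2,2-dimethyl-2H-chromene-6-carboxylate
Conditions: PhNEt2, 190 °C
Reagents that add atoms: none
Why: Aryl propargyl ether Claisen rearrangement to the only free ortho carbon, then tautomerization, 1,5-H shift and oxa-6π electrocyclization should close the 2,2-dimethylchromene ring; no stereocentre is formed.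

Step 3
Reactants: 4 chromene phenol
Product: 5 methyl 2,2-dimethyl-8-[(triisopropylsilyl)oxy]-2H-chromene-6-carboxylate
Conditions: TIPSCl, imidazole, DMF, rt
Reagents that add atoms: triisopropylsilyl chloride, CC(C)[Si](Cl)(C(C)C)C(C)C
Why: Standard silyl ether formation; an aryl TIPS ether should withstand the basic hypochlorite, hydride and amide-base steps that follow and offers no C–H bond within reach of the later carbenoid.

Step 4
Reactants: 5 chromene TIPS ether
Product: 6 methyl (3S,4S)-3,4-epoxy-2,2-dimethyl-8-[(triisopropylsilyl)oxy]chromane-6-carboxylate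
Conditions: (S,S)-Mn(salen)Cl (3 mol %), 4-phenylpyridine N-oxide, aq. NaOCl (pH 11.3), CH2Cl2, 0 °C
Reagents that add atoms: sodium hypochlorite, [Na+].[O-]Cl
Why: Jacobsen–Katsuki epoxidation, for which cis-configured conjugated 2,2-dimethylchromenes are among the best substrates; the (S,S)-catalyst should deliver oxygen to the face that gives the (3S,4S)-epoxide, which fixes the future chroman C3 centre.

Step 5
Reactants: 6 epoxy ester
Product: 7 (3S)-6-(hydroxymethyl)-2,2-dimethyl-8-[(triisopropylsilyl)oxy]chroman-3-ol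
Conditions: LiAlH4, THF, 0 °C → rt; Rochelle salt work-up
Reagents that add atoms: none
Why: LiAlH4 reduces the ester to the benzylic alcohol and opens the epoxide by SN2 hydride attack at the benzylic C4 (activated and far less hindered than the neopentyl C3), so the C3–O bond and its (S)-configuration stay untouched.

Step 6
Reactants: 8 1-(2,4,6-trihydroxyphenyl)ethan-1-one
Product: 9 1-{2-hydroxy-4,6-bis[(triisopropylsilyl)oxy]phenyl}ethan-1-one
Conditions: TIPSCl (2.1 equiv), imidazole, DMF, 0 °C → rt
Reagents that add atoms: triisopropylsilyl chloride, CC(C)[Si](Cl)(C(C)C)C(C)C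
Why: Silylation should take the free 4-OH and one of the two equivalent ortho OH groups, while the last OH stays locked in the hydrogen bond to the ketone, the usual outcome of twofold protection of phloroacetophenone.

Step 7
Reactants: 9 bis-TIPS acetophenone; 7 chromanol benzylic alcohol
Product: 10 1-{2-({(3S)-3-hydroxy-2,2-dimethyl-8-[(triisopropylsilyl)oxy]chroman-6-yl}methoxy)-4,6-bis[(triisopropylsilyl)oxy]phenyl}ethan-1-one
Conditions: PPh3, DIAD, toluene/THF, 0 °C → rt
Reagents that add atoms: none
Why: Mitsunobu etherification: the acyl-activated phenol is acidic enough to protonate the betaine and should displace the oxyphosphonium of the primary benzylic alcohol, while the hindered neopentyl-type secondary alcohol stays untouched, so no stereocentre is involved.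

Step 8
Reactants: 10 hydroxy ether
Product: 11 1-{2-({(3S)-2,2-dimethyl-3-[(triethylsilyl)oxy]-8-[(triisopropylsilyl)oxy]chroman-6-yl}methoxy)-4,6-bis[(triisopropylsilyl)oxy]phenyl}ethan-1-one
Conditions: TESCl, imidazole, DMAP (cat.), DMF, rt
Reagents that add atoms: triethylsilyl chloride, CC[Si](Cl)(CC)CC
Why: Silyl ether formation masks the secondary alcohol against the amide base and against O–H insertion of the carbenoid; TES is chosen because fluoride removes it together with the aryl TIPS groups.

Step 9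
Reactants: 11 methyl ketone
Product: 13 2-diazo-1-{2-({(3S)-2,2-dimethyl-3-[(triethylsilyl)oxy]-8-[(triisopropylsilyl)oxy]chroman-6-yl}methoxy)-4,6-bis[(triisopropylsilyl)oxy]phenyl}ethan-1-one, via trifluoroacetyl diketone 12 (not isolated)
Conditions: LiHMDS, THF, −78 °C; CF3CO2CH2CF3, −78 °C; NH4Cl work-up; then MsN3, Et3N, H2O (1 equiv), MeCN, rt
Reagents that add atoms: 2,2,2-trifluoroethyl trifluoroacetate, O=C(OCC(F)(F)F)C(F)(F)F (trifluoroacetyl group of 12 only); methanesulfonyl azide, CS(=O)(=O)N=[N+]=[N-] (the two diazo nitrogens of 13)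
Why: Detrifluoroacetylative (Regitz-type) diazo transfer: kinetic enolization and Claisen acylation activate the methyl group, and the sulfonyl azide then transfers N2 with loss of the trifluoroacetyl group as the N-sulfonyl amide, which should give the terminal α-diazoketone without touching the silyl ethers.

Step 10
Reactants: 13 diazoketone
Product: 14 (2S)-2-{(3S)-2,2-dimethyl-3-[(triethylsilyl)oxy]-8-[(triisopropylsilyl)oxy]chroman-6-yl}-5,7-bis[(triisopropylsilyl)oxy]chroman-4-one
Conditions: Rh2(PTTL)4 (1 mol %, enantiomer chosen for the 2S product), CH2Cl2, 0 °C, slow addition of 13 at high dilution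
Reagents that add atoms: none
Why: The Rh(II) carboxylate extrudes N2 from 13 to give an electrophilic acyl carbenoid at the future C3, which inserts through a concerted, hydride-transfer-like three-centre transition state into one of the two diastereotopic C–H bonds of the O1–CH2–Ar methylene and so forms the C2–C3 bond; the closest known reaction type is the chiral Rh(II)-carboxylate-catalysed intramolecular C–H insertion of 2-alkoxyaryl α-diazoketones to 2-substituted chroman-4-ones. Ring C is closed as a 1,6-insertion through a six-membered chair-like transition state (C3–C4–C4a–C8a–O1–C2), the only insertion within reach because the 1,5-position is O1 itself. The new stereocentre C2 is set by the catalyst, whose chiral carboxylate pocket selects one diastereotopic hydrogen; the (3S)-chromanyl centre is too remote to compete. The step needs chemoselectivity for C–H insertion over oxonium ylide formation with [1,2]-benzyl shift and over O-closure after complete hydride transfer: the target C–H is doubly activated (α to O1 and benzylic to the para-oxygenated B ring), O1 is a weakly basic vinylogous-ester oxygen, and the bulky ortho OTIPS group twists the acyl carbenoid out of the A-ring plane, which should disfavour the planar five-membered ylide but fit the insertion geometry. No activating ester is placed on C3, because a 3-acyl flavanone would epimerize at C2 by retro-oxa-Michael opening, so the product should leave the step configurationally stable.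

Step 11
Reactants: 14 persilylated flavanone
Product: 15 Sigmoidin D, (2S)-2-[(3S)-3,8-dihydroxy-2,2-dimethylchroman-6-yl]-5,7-dihydroxychroman-4-one
Conditions: TBAF, AcOH (1:1, excess), THF, 0 °C → rt
Reagents that add atoms: none
Why: Fluoride cleaves all four Si–O bonds (silyl ether deprotection) while the acetic acid buffer keeps the phenols protonated, so base-induced retro-oxa-Michael opening of ring C and loss of the C2 configuration should be avoided.

**Compound list**

1 | methyl 3,4-dihydroxybenzoate | COC(=O)c1ccc(O)c(O)c1 | starting material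
2 | 3-chloro-3-methylbut-1-yne | C#CC(C)(C)Cl | starting material
3 | methyl 3-hydroxy-4-[(2-methylbut-3-yn-2-yl)oxy]benzoate | COC(=O)c1ccc(OC(C)(C)C#C)c(O)c1 | intermediate
4 | methyl 8-hydroxy-2,2-dimethyl-2H-chromene-6-carboxylate | COC(=O)c1cc(O)c2OC(C)(C)C=Cc2c1 | intermediate
5 | methyl 2,2-dimethyl-8-[(triisopropylsilyl)oxy]-2H-chromene-6-carboxylate | COC(=O)c1cc(O[Si](C(C)C)(C(C)C)C(C)C)c2OC(C)(C)C=Cc2c1 | intermediate
6 | methyl (3S,4S)-3,4-epoxy-2,2-dimethyl-8-[(triisopropylsilyl)oxy]chromane-6-carboxylate | COC(=O)c1cc(O[Si](C(C)C)(C(C)C)C(C)C)c2OC(C)(C)[C@H]3O[C@H]3c2c1 | intermediate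
7 | (3S)-6-(hydroxymethyl)-2,2-dimethyl-8-[(triisopropylsilyl)oxy]chroman-3-ol | OCc1cc(O[Si](C(C)C)(C(C)C)C(C)C)c2OC(C)(C)[C@@H](O)Cc2c1 | intermediate
8 | 1-(2,4,6-trihydroxyphenyl)ethan-1-one (phloroacetophenone) | CC(=O)c1c(O)cc(O)cc1O | starting material
9 | 1-{2-hydroxy-4,6-bis[(triisopropylsilyl)oxy]phenyl}ethan-1-one | CC(=O)c1c(O)cc(O[Si](C(C)C)(C(C)C)C(C)C)cc1O[Si](C(C)C)(C(C)C)C(C)C | intermediate
10 | 1-{2-({(3S)-3-hydroxy-2,2-dimethyl-8-[(triisopropylsilyl)oxy]chroman-6-yl}methoxy)-4,6-bis[(triisopropylsilyl)oxy]phenyl}ethan-1-one | CC(=O)c1c(OCc2cc(O[Si](C(C)C)(C(C)C)C(C)C)c3OC(C)(C)[C@@H](O)Cc3c2)cc(O[Si](C(C)C)(C(C)C)C(C)C)cc1O[Si](C(C)C)(C(C)C)C(C)C | intermediate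
11 | 1-{2-({(3S)-2,2-dimethyl-3-[(triethylsilyl)oxy]-8-[(triisopropylsilyl)oxy]chroman-6-yl}methoxy)-4,6-bis[(triisopropylsilyl)oxy]phenyl}ethan-1-one | CC(=O)c1c(OCc2cc(O[Si](C(C)C)(C(C)C)C(C)C)c3OC(C)(C)[C@@H](O[Si](CC)(CC)CC)Cc3c2)cc(O[Si](C(C)C)(C(C)C)C(C)C)cc1O[Si](C(C)C)(C(C)C)C(C)C | intermediate
12 | 4,4,4-trifluoro-1-{2-({(3S)-2,2-dimethyl-3-[(triethylsilyl)oxy]-8-[(triisopropylsilyl)oxy]chroman-6-yl}methoxy)-4,6-bis[(triisopropylsilyl)oxy]phenyl}butane-1,3-dione | O=C(CC(=O)C(F)(F)F)c1c(OCc2cc(O[Si](C(C)C)(C(C)C)C(C)C)c3OC(C)(C)[C@@H](O[Si](CC)(CC)CC)Cc3c2)cc(O[Si](C(C)C)(C(C)C)C(C)C)cc1O[Si](C(C)C)(C(C)C)C(C)C | intermediate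
13 | 2-diazo-1-{2-({(3S)-2,2-dimethyl-3-[(triethylsilyl)oxy]-8-[(triisopropylsilyl)oxy]chroman-6-yl}methoxy)-4,6-bis[(triisopropylsilyl)oxy]phenyl}ethan-1-one | [N-]=[N+]=CC(=O)c1c(OCc2cc(O[Si](C(C)C)(C(C)C)C(C)C)c3OC(C)(C)[C@@H](O[Si](CC)(CC)CC)Cc3c2)cc(O[Si](C(C)C)(C(C)C)C(C)C)cc1O[Si](C(C)C)(C(C)C)C(C)C | intermediate
14 | (2S)-2-{(3S)-2,2-dimethyl-3-[(triethylsilyl)oxy]-8-[(triisopropylsilyl)oxy]chroman-6-yl}-5,7-bis[(triisopropylsilyl)oxy]chroman-4-one | CC1(C)Oc2c(O[Si](C(C)C)(C(C)C)C(C)C)cc([C@@H]3CC(=O)c4c(O[Si](C(C)C)(C(C)C)C(C)C)cc(O[Si](C(C)C)(C(C)C)C(C)C)cc4O3)cc2C[C@@H]1O[Si](CC)(CC)CC | intermediate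
15 | Sigmoidin D, (2S)-2-[(3S)-3,8-dihydroxy-2,2-dimethylchroman-6-yl]-5,7-dihydroxychroman-4-one | CC1(C)Oc2c(O)cc([C@@H]3CC(=O)c4c(O)cc(O)cc4O3)cc2C[C@@H]1O | target

**Summary**

Total step count: 11. Longest linear sequence: 10 steps (steps 1–5 and 7–11, from compound 1).

**Steps most likely to fail, with fallbacks**

Step 10. The carbenoid may be diverted by attack of the ether oxygen (oxonium ylide, then [1,2]-benzyl shift to a benzofuranone). A fully hydride-transferred zwitterion may also close through the enolate oxygen instead of carbon, or an acceptor-only carbenoid may discriminate the diastereotopic C–H bonds poorly. The fallback gives up C–C ring closure for a diastereoselective oxa-Michael closure on an activated chalcone; it sets out from 7 and 9 and comes back at 15. MnO2 (CH2Cl2, rt) should oxidize only the benzylic alcohol of 7 to (3S)-3-hydroxy-2,2-dimethyl-8-[(triisopropylsilyl)oxy]chromane-6-carbaldehyde F1. The lithium dianion of 9 (LiHMDS, THF, −78 °C) is C-acylated with Boc2O to tert-butyl 3-{2-hydroxy-4,6-bis[(triisopropylsilyl)oxy]phenyl}-3-oxopropanoate F2. Knoevenagel condensation of F1 with F2 (piperidine, AcOH, toluene, molecular sieves) gives the alkylidene β-ketoester F3. A cinchona-derived bifunctional thiourea (the pseudo-enantiomer that delivers 2S, toluene, −25 °C) should close ring C by intramolecular oxa-Michael addition of the free 2'-OH, giving the 3-tert-butoxycarbonyl flavanone F4. TsOH (toluene, 80 °C) removes the ester as isobutene and CO2 to give the tris-TIPS flavanone F5, which is desilylated under the conditions of step 11 to 15.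

Step 7. The chelated, hindered phenol may fail to attack, or the ionized p-alkoxybenzyl electrophile may alkylate a ring carbon of the electron-rich A ring instead of oxygen. The fallback replaces the redox condensation by SN2 alkylation with a preformed halide; it sets out from 7 and comes back at 10. Appel bromination (CBr4, PPh3, CH2Cl2, 0 °C) of the primary benzylic alcohol gives (3S)-6-(bromomethyl)-2,2-dimethyl-8-[(triisopropylsilyl)oxy]chroman-3-ol F6, used crude. Williamson alkylation of 9 with F6 (K2CO3, TBAI cat., acetone, rt) should then give 10.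

Step 9. The ortho TIPS group may migrate from the phenol oxygen to the enolate oxygen, or acyl transfer to the hindered ketone enolate may be incomplete. The fallback avoids any enolate; it sets out from 11 and comes back at 13. Condensation with DMF dimethyl acetal (neat, 90 °C) gives the enaminone (E)-3-(dimethylamino)-1-{2-({(3S)-2,2-dimethyl-3-[(triethylsilyl)oxy]-8-[(triisopropylsilyl)oxy]chroman-6-yl}methoxy)-4,6-bis[(triisopropylsilyl)oxy]phenyl}prop-2-en-1-one F7. Cycloaddition–fragmentation with MsN3 (CH2Cl2, rt) should then give 13 with loss of the N-sulfonyl formamidine.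

**Further compounds**

F1 | step 10 | (3S)-3-hydroxy-2,2-dimethyl-8-[(triisopropylsilyl)oxy]chromane-6-carbaldehyde | O=Cc1cc(O[Si](C(C)C)(C(C)C)C(C)C)c2OC(C)(C)[C@@H](O)Cc2c1
F2 | step 10 | tert-butyl 3-{2-hydroxy-4,6-bis[(triisopropylsilyl)oxy]phenyl}-3-oxopropanoate | CC(C)(C)OC(=O)CC(=O)c1c(O)cc(O[Si](C(C)C)(C(C)C)C(C)C)cc1O[Si](C(C)C)(C(C)C)C(C)C
F3 | step 10 | tert-butyl 2-{2-hydroxy-4,6-bis[(triisopropylsilyl)oxy]benzoyl}-3-{(3S)-3-hydroxy-2,2-dimethyl-8-[(triisopropylsilyl)oxy]chroman-6-yl}prop-2-enoate (E/Z mixture) | CC(C)(C)OC(=O)C(=Cc1cc(O[Si](C(C)C)(C(C)C)C(C)C)c2OC(C)(C)[C@@H](O)Cc2c1)C(=O)c1c(O)cc(O[Si](C(C)C)(C(C)C)C(C)C)cc1O[Si](C(C)C)(C(C)C)C(C)C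
F4 | step 10 | tert-butyl (2S)-2-{(3S)-3-hydroxy-2,2-dimethyl-8-[(triisopropylsilyl)oxy]chroman-6-yl}-4-oxo-5,7-bis[(triisopropylsilyl)oxy]chromane-3-carboxylate (C3 epimers) | CC1(C)Oc2c(O[Si](C(C)C)(C(C)C)C(C)C)cc([C@@H]3C(C(=O)OC(C)(C)C)C(=O)c4c(O[Si](C(C)C)(C(C)C)C(C)C)cc(O[Si](C(C)C)(C(C)C)C(C)C)cc4O3)cc2C[C@@H]1O
F5 | step 10 | (2S)-2-{(3S)-3-hydroxy-2,2-dimethyl-8-[(triisopropylsilyl)oxy]chroman-6-yl}-5,7-bis[(triisopropylsilyl)oxy]chroman-4-one | CC1(C)Oc2c(O[Si](C(C)C)(C(C)C)C(C)C)cc([C@@H]3CC(=O)c4c(O[Si](C(C)C)(C(C)C)C(C)C)cc(O[Si](C(C)C)(C(C)C)C(C)C)cc4O3)cc2C[C@@H]1O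
F6 | step 7 | (3S)-6-(bromomethyl)-2,2-dimethyl-8-[(triisopropylsilyl)oxy]chroman-3-ol | BrCc1cc(O[Si](C(C)C)(C(C)C)C(C)C)c2OC(C)(C)[C@@H](O)Cc2c1
F7 | step 9 | (E)-3-(dimethylamino)-1-{2-({(3S)-2,2-dimethyl-3-[(triethylsilyl)oxy]-8-[(triisopropylsilyl)oxy]chroman-6-yl}methoxy)-4,6-bis[(triisopropylsilyl)oxy]phenyl}prop-2-en-1-one | CN(C)/C=C/C(=O)c1c(OCc2cc(O[Si](C(C)C)(C(C)C)C(C)C)c3OC(C)(C)[C@@H](O[Si](CC)(CC)CC)Cc3c2)cc(O[Si](C(C)C)(C(C)C)C(C)C)cc1O[Si](C(C)C)(C(C)C)C(C)C
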